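All runs are simulated with constants of no real substance; noise was put on by code.

28.7% of X at 0.667 h, 28.5% at 3.00 h: Tuesday's flask had stopped making X before its first sample.

all flasks: Q 10 mol%
- Tuesday's: Z 0.50 M; the very flask that is asked about, followed so far
- Wednesday's: Z 1 M; run made earlier
- flask: Z 0.50 M; time 8.0 h

| run | time / h | X / % | E / % |
|---|---|---|---|
| Tuesday's | 0.667 | 28.7 | 6.7 |
| Tuesday's | 1.33 | 28.8 | 6.9 |
| Tuesday's | 2.00 | 29.1 | 7.1 |
| Tuesday's | 2.50 | 29.2 | 7.1 |
| Tuesday's | 3.00 | 28.5 | 6.9 |
| Wednesday's | 1.00 | 42.8 | 9.3 |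
| Wednesday's | 2.50 | 43.3 | 8.8 |
| Wednesday's | 3.00 | 43.5 | 9.1 |
| Wednesday's | 5.00 | 42.8 | 8.9 |
| Wednesday's | 6.00 | 42.6 | 8.8 |

(scatter of a reading: 0.3 percentage points)
- percentages count the Z that a species holds: one L counts as two
- the numbers in the tables scatter with a standard deviation of 0.3 percentage points
- on the list of suspects stand: Z <-> D; Z + Q -> Q + X; Q + D -> Q + E; Z <-> G; 2 Z -> L; Q -> J
- ratio of X to E at 25 s
- ratio of X to E at 12 min
- ratio of X to E at 8.0 h

*What does the ratio of X to E measure?* Take the suspects Z + Q → X and Q + D → E and divide one rate by the other. Q stands in both, so it cancels; Z and D do not, and D has to build from Z, so the ratio of the rates still moves with time. What remains is the selectivity: Z over D, times a ratio of rate constants.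

*Then why read a ratio at 8.0 h, with no sample beyond 3.00 h?* X and E stay flat within the scatter, which fits Q → J having ended both steps. I take the frozen ratio R, total X over total E across a run's readings. For Tuesday's flask that is 4.16, and I commit to it for 8.0 h.

*Is R a constant, then?* No. Wednesday's run reads 4.79, higher. At a fixed loading of 10 mol%, the frozen-ratio gradient g, the rise of R per molar of Z charged, is 1.26 M⁻¹. Two points give a line, not a proof of one.

*And at 25 s?* No reading reaches that early, so I give no number.

The forecast says 60 at 25 s, 4.8 at 12 min and 4.16 at 8.0 h, the last equal to my reading, and adds: “No early data exist, so the 25 s value is a rough guess”.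

The flask gives 70.9 at 25 s, 4.76 at 12 min and 4.27 at 8.0 h: the forecast is low at 25 s and holds at the other two times.

    Z ⇌ D (K = 2.00, k = 0.00214 s⁻¹)
    Z + Q → Q + X (k = 0.0454 M⁻¹ s⁻¹)
    Q + D → Q + E (k = 0.0241 M⁻¹ s⁻¹)
    Z ⇌ G (K = 0.825, k = 1.88 × 10⁻⁴ s⁻¹)
    2 Z → L (k = 0.00206 M⁻¹ s⁻¹)
    Q → J (k = 0.00331 s⁻¹)

Q's half-life by Q → J alone is 0.058 h, shorter than the 0.421 h by which the path 2 Z → L has done half its turnover up to 8.0 h. In this flask X stands at 29.0% at 0.800 h, with >99.9% of the turnover of Z + Q → X behind it, while L climbs from 27.0% to 47.8% by 8.00 h.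

For the same flask with 1.2 M of Z, g carried on from Wednesday's reading gives 5.04. The computed ratio at 8.0 h is 4.98.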